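**Plan**
Numbering of each half: C1 OH, C2 acetyl, C3 methyl, C8 OH, biaryl bond C7–C7'.
Cuts: the C8/C8' hydroxyls are masked as methyl ethers. Then C1–C2 and C3–C4 are cut in both halves at once (four bonds), and C7–C7' is cut last.
Enabling feature: in ring C1–C2–C3–C4–C4a–C8a, C1 (acid oxidation level) and C4 (a CH) sit on the adjacent carbons C8a and C4a of ring C4a–C5–C6–C7–C8–C8a, which is an ortho-toluate. C2(acetyl)–C3(methyl) is the α,β-pair of the methyl enol ether of acetylacetone.
Forward: 2-bromo-5-methylphenol supplies the inner benzene rings. Its one free ortho carbon takes the ester carbon, the bromide makes C7–C7' by homocoupling, both outer rings close in one operation, and ether cleavage ends the route.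
Stereochemistry: none to set. The target has no stereocentre, and the sp3 centres that arise during ring closure vanish on aromatisation.

Key step: step 6

Assumption: the SMILES carries no stereodescriptor and the C7–C7' axis has only OH and H as ortho substituents on each ring, so it rotates freely at room temperature. Stypandrol is therefore treated as a single achiral compound.

**Step 1**
Reactants: 1 2-bromo-5-methylphenol
Product: 3 3-bromo-2-hydroxy-6-methylbenzaldehyde, via benzylic alcohol 2 (not isolated)
Conditions: MgCl2, Et3N, (CH2O)n, MeCN, reflux; then 1 M HCl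
Reagents that add atoms: paraformaldehyde (formaldehyde), C=O
Why: Casnati–Skattebøl ortho-formylation: the magnesium phenoxide hands formaldehyde to an ortho carbon through a six-membered chelate, bromine blocks C2 so that C6 is the only site open, and a second formaldehyde accepts hydride from the magnesium alkoxide of 2 (Oppenauer-type step) to leave the aldehyde.

**Step 2**
Reactants: 3 3-bromo-2-hydroxy-6-methylbenzaldehyde
Product: 4 3-bromo-2-hydroxy-6-methylbenzoic acid
Conditions: NaClO2, H2NSO3H, dioxane–H2O, 0 °C → rt
Reagents that add atoms: sodium chlorite, [Na+].[O-]Cl=O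
Why: Lindgren–Pinnick oxidation: chlorous acid adds to the formyl group and fragments to the acid without needing room around the doubly ortho-substituted carbonyl, and sulfamic acid intercepts the hypochlorous acid before it can chlorinate the free phenol ring, as is standard for hydroxybenzaldehydes.

**Step 3**
Reactants: 4 3-bromo-2-hydroxy-6-methylbenzoic acid
Product: 6 methyl 3-bromo-2-methoxy-6-methylbenzoate, via methyl 3-bromo-2-hydroxy-6-methylbenzoate 5 (not isolated)
Conditions: MeI (3 equiv), K2CO3, DMF, rt → 50 °C
Reagents that add atoms: iodomethane, CI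
Why: Double SN2 O-methylation (carboxylate alkylation, then Williamson ether synthesis): bond formation takes place at the methyl carbon of MeI and not at the shielded carboxyl carbon, so the 2,6-disubstitution that defeats Fischer esterification is irrelevant, and the aryl bromide is inert.

**Step 4**
Reactants: 6 methyl 3-bromo-2-methoxy-6-methylbenzoate (two molecules)
Product: 7 dimethyl 2,2'-dimethoxy-4,4'-dimethylbiphenyl-3,3'-dicarboxylate
Conditions: NiBr2(PPh3)2 (10 mol %), Zn, Et4NI, THF, 50 °C
Reagents that add atoms: none
Why: Nickel(0)-catalysed Ullmann-type reductive homocoupling with zinc as terminal reductant: oxidative addition into C–Br, aryl exchange between nickel centres and reductive elimination join the two C3 carbons (the future C7–C7' bond), esters and methyl ethers are untouched, and a single ortho methoxy group per ring is within the steric tolerance of the method.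

**Step 5**
Reactants: 8 pentane-2,4-dione
Product: 9 (E)-4-methoxypent-3-en-2-one
Conditions: HC(OMe)3, p-TsOH·H2O (cat.), MeOH, 55 °C; distillation
Reagents that add atoms: trimethyl orthoformate, COC(OC)OC
Why: Acid-catalysed ketalisation of one carbonyl group by the orthoester and loss of methanol give the conjugated enol ether (vinylogous ester), a standard preparation in which the symmetry of 8 rules out regioisomers and the E isomer is the thermodynamically preferred one; the alkene geometry is lost again in step 6.

**Step 6**
Reactants: 7 dimethyl 2,2'-dimethoxy-4,4'-dimethylbiphenyl-3,3'-dicarboxylate; 9 (E)-4-methoxypent-3-en-2-one (two molecules per molecule of 7)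
Product: 12 8,8'-di-O-methylstypandrol (2,2'-diacetyl-1,1'-dihydroxy-8,8'-dimethoxy-3,3'-dimethyl-7,7'-binaphthalene), via dilithiated bis-toluate 10 (not isolated), via bis(acetylmethoxytetralone) 11 (not isolated)
Conditions: LDA (2.4 equiv), THF, −78 °C; 9 (2.6 equiv), −78 °C (1 h) → rt; 1 M HCl
Reagents that add atoms: none
Why: This is a Staunton–Weinreb annulation (toluate anion plus β-alkoxy enone) run at both ends of the biphenyl. LDA removes one proton from each aryl methyl group, acidified by its ortho ester, to give dianion 10, and each delocalised benzylic carbanion attacks the methoxy- and methyl-bearing β-carbon of 9, which forms C4–C3 and C4'–C3'. Each ketone enolate so released acylates through its internal carbon on the neighbouring ester, a 6-(enolexo)-exo-trig Claisen closure for each of the two new rings, which forms C2–C1 and C2'–C1' and leads to 11. E1cB loss of methoxide from C3 and tautomerisation of the C4 methylene then give the lithium naphtholates, so the four transient sp3 centres of 11 disappear and no stereocentre remains to be controlled. The step needs 1,4-addition to outrun 1,2-addition and proton transfer from the methyl groups of 9 at both sites: the soft anion and the vinylogous-ester character of the carbonyl group direct attack to the β-carbon, and holding the mixture at −78 °C until both additions are over keeps the methanol that ring closure releases away from unreacted carbanion. The regiochemistry is fixed because the adjacent ester is the only electrophile each enolate can reach, the two reacting sites point away from each other along the biaryl axis, and the 2,6-disubstituted esters are too shielded for intermolecular self-condensation at this temperature.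

**Step 7**
Reactants: 12 8,8'-di-O-methylstypandrol
Product: 13 stypandrol (2,2'-diacetyl-1,1',8,8'-tetrahydroxy-3,3'-dimethyl-7,7'-binaphthalene)
Conditions: BBr3 (6 equiv), CH2Cl2, −78 → 0 °C, Ar; then ice–water
Reagents that add atoms: none
Why: Boron tribromide cleavage of aryl methyl ethers: boron binds the twisted, electron-rich C8/C8' methoxy oxygens (helped by the peri C1–O–B linkage), bromide removes the methyl groups by SN2, no selectivity is required because every O-methyl group has to go, and the boron chelates of the o-hydroxyacetyl units hydrolyse on aqueous work-up.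

**Compound list**
1 | 2-bromo-5-methylphenol | Cc1ccc(Br)c(O)c1 | starting material
2 | 6-bromo-2-(hydroxymethyl)-3-methylphenol (present as its magnesium alkoxide, not isolated) | Cc1ccc(Br)c(O)c1CO | intermediate
3 | 3-bromo-2-hydroxy-6-methylbenzaldehyde | Cc1ccc(Br)c(O)c1C=O | intermediate
4 | 3-bromo-2-hydroxy-6-methylbenzoic acid | Cc1ccc(Br)c(O)c1C(=O)O | intermediate
5 | methyl 3-bromo-2-hydroxy-6-methylbenzoate (not isolated) | COC(=O)c1c(C)ccc(Br)c1O | intermediate
6 | methyl 3-bromo-2-methoxy-6-methylbenzoate | COC(=O)c1c(C)ccc(Br)c1OC | intermediate
7 | dimethyl 2,2'-dimethoxy-4,4'-dimethylbiphenyl-3,3'-dicarboxylate | COC(=O)c1c(C)ccc(-c2ccc(C)c(C(=O)OC)c2OC)c1OC | intermediate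
8 | pentane-2,4-dione | CC(=O)CC(C)=O | starting material
9 | (E)-4-methoxypent-3-en-2-one | CO/C(C)=C/C(C)=O | intermediate
10 | dimethyl 4,4'-bis(lithiomethyl)-2,2'-dimethoxybiphenyl-3,3'-dicarboxylate (not isolated) | COC(=O)c1c(C[Li])ccc(-c2ccc(C[Li])c(C(=O)OC)c2OC)c1OC | intermediate
11 | 2,2'-diacetyl-3,3',8,8'-tetramethoxy-3,3'-dimethyl-3,3',4,4'-tetrahydro-7,7'-binaphthalene-1,1'(2H,2'H)-dione (not isolated; diastereomer mixture, all four sp3 centres erased on aromatisation) | CC(=O)C1C(=O)c2c(OC)c(-c3ccc4c(c3OC)C(=O)C(C(C)=O)C(C)(OC)C4)ccc2CC1(C)OC | intermediate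
12 | 8,8'-di-O-methylstypandrol (2,2'-diacetyl-1,1'-dihydroxy-8,8'-dimethoxy-3,3'-dimethyl-7,7'-binaphthalene) | CC(=O)c1c(C)cc2ccc(-c3ccc4cc(C)c(C(C)=O)c(O)c4c3OC)c(OC)c2c1O | intermediate
13 | stypandrol | CC(=O)c1c(C)cc2ccc(-c3ccc4cc(C)c(C(C)=O)c(O)c4c3O)c(O)c2c1O | target

**Totals**
Total steps: 7. Longest linear sequence: 6 (steps 1, 2, 3, 4, 6, 7).

**Steps most likely to fail**

Step 6. The double annulation may stall after one end. Possible causes are proton transfer from the methyl groups of 9 to a benzylic carbanion, 1,2-addition followed by lactonisation, or quenching of the second carbanion by methanol released when the first ring closes.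
The fallback inverts the order of events: the annulation is run once per molecule on the monomer, and the biaryl bond is made last.
- It sets out from 6, which is deprotonated with LDA (1.1 equiv, THF, −78 °C) to methyl 3-bromo-6-(lithiomethyl)-2-methoxybenzoate F1.
- With 9, the same Michael–Claisen–elimination sequence should give 1-(7-bromo-1-hydroxy-8-methoxy-3-methylnaphthalen-2-yl)ethan-1-one F2. Incomplete conversion here only returns 6, which can be separated and recycled.
- Part of F2 is converted by Miyaura borylation (B2pin2, PdCl2(dppf), KOAc, dioxane, 90 °C) into 1-[1-hydroxy-8-methoxy-3-methyl-7-(4,4,5,5-tetramethyl-1,3,2-dioxaborolan-2-yl)naphthalen-2-yl]ethan-1-one F3.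
- Suzuki–Miyaura coupling of this boronate with the rest of the bromide (Pd(OAc)2, SPhos, K3PO4, toluene–H2O, 90 °C) comes back to the route at 12.

Step 4. Hydrodebromination of the arylnickel intermediate, or slow aryl exchange between two ortho-methoxy-substituted nickel centres, may erode the homocoupling.
The fallback differentiates the two halves.
- Setting out from 6, Miyaura borylation (B2pin2, PdCl2(dppf), KOAc, dioxane, 90 °C) gives methyl 2-methoxy-6-methyl-3-(4,4,5,5-tetramethyl-1,3,2-dioxaborolan-2-yl)benzoate F4.
- Suzuki–Miyaura cross-coupling of this boronate with a second portion of 6 (Pd(OAc)2, SPhos, K3PO4, toluene–H2O) comes back to the route at 7.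

Step 1. Attack at the crowded carbon between OH and CH3 of the bromine-deactivated ring may be too slow, so that O-methoxymethylation and diarylmethane formation take over.
The fallback brings in the carboxyl carbon after the biaryl bond, as an electrophile for an aryllithium.
- Setting out from 1, O-methylation (MeI, K2CO3, acetone) gives 1-bromo-2-methoxy-4-methylbenzene F5.
- Nickel/zinc homocoupling gives 2,2'-dimethoxy-4,4'-dimethylbiphenyl F6.
- Double directed ortho-metalation (n-BuLi, TMEDA, Et2O, 0 °C → rt), for which C3 and C3' are the only positions ortho to a methoxy group, gives 3,3'-dilithio-2,2'-dimethoxy-4,4'-dimethylbiphenyl F7.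
- Quenching with methyl chloroformate at −78 °C comes back to the route at 7.

**Further compounds**
F1 | step 6 | methyl 3-bromo-6-(lithiomethyl)-2-methoxybenzoate | COC(=O)c1c(C[Li])ccc(Br)c1OC
F2 | step 6 | 1-(7-bromo-1-hydroxy-8-methoxy-3-methylnaphthalen-2-yl)ethan-1-one | CC(=O)c1c(C)cc2ccc(Br)c(OC)c2c1O
F3 | step 6 | 1-[1-hydroxy-8-methoxy-3-methyl-7-(4,4,5,5-tetramethyl-1,3,2-dioxaborolan-2-yl)naphthalen-2-yl]ethan-1-one | CC(=O)c1c(C)cc2ccc(B3OC(C)(C)C(C)(C)O3)c(OC)c2c1O
F4 | step 4 | methyl 2-methoxy-6-methyl-3-(4,4,5,5-tetramethyl-1,3,2-dioxaborolan-2-yl)benzoate | COC(=O)c1c(C)ccc(B2OC(C)(C)C(C)(C)O2)c1OC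
F5 | step 1 | 1-bromo-2-methoxy-4-methylbenzene | COc1cc(C)ccc1Br
F6 | step 1 | 2,2'-dimethoxy-4,4'-dimethylbiphenyl | COc1cc(C)ccc1-c1ccc(C)cc1OC
F7 | step 1 | 3,3'-dilithio-2,2'-dimethoxy-4,4'-dimethylbiphenyl | COc1c([Li])c(C)ccc1-c1ccc(C)c([Li])c1OC
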